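**Plan**

1. Retrosynthesis: the B-ring silyl ether is removed last. The pyran ring is then cut at C4–C4a and at O1–C8a, so ring A leaves as one dearomatised C6 unit (p-benzoquinone mono-dimethyl ketal) and ring B keeps the chain BrCH2–CH(Ar)–CH2O–. That bromide is traced to an achiral 3-aryloxetane, and the aryl group to 2,6-dimethoxyphenol.
2. Enabling feature: ring A (C4a–C5–C6–C7–C8–C8a) carries a single substituent, the C7 hydroxyl, para to C4a and meta to C8a. C4a, C8a and C7 therefore map onto the carbonyl carbon, a β-carbon and the ketal carbon of a quinone monoketal. C4a can then be made by carbanion addition and C8a by oxa-Michael addition, and loss of water returns the phenol.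
3. Forward: ring B is built on 2,6-dimethoxyphenol by two methoxy-directed brominations, each followed by a cross-coupling (oxetan-3-yl, then 1,1-dimethylallyl). The oxetane is opened to the C4–C3–C2 chain, ring A is attached and the pyran ring closed in one flask while ring A aromatises, and desilylation ends the route.
4. Stereochemistry: the single stereocentre C3 (S) comes from a catalyst-controlled enantioselective desymmetrisation of the oxetane with bromide (step 6) and is not touched afterwards.

Key step: step 8

Remark: the target is read as the (3S)-isoflavan. The hand of the squaramide catalyst in step 6 is chosen to give the (S)-bromide and is to be confirmed there. Ar* stands for 2,4-dimethoxy-5-(2-methylbut-3-en-2-yl)-3-{[tri(propan-2-yl)silyl]oxy}phenyl.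

**Step 1**
Reactants: 1 2,6-dimethoxyphenol
Product: 2 (2,6-dimethoxyphenoxy)tri(propan-2-yl)silane
Conditions: TIPSCl, imidazole, DMF, 50 °C
Reagents that add atoms: chlorotri(propan-2-yl)silane, CC(C)[Si](Cl)(C(C)C)C(C)C
Why: Imidazole-mediated silylation of a phenol; TIPS should survive aqueous phosphate (step 5), TMSBr (step 6), tert-butyllithium and dilute acid (step 8), and, twisted out of plane between two methoxy groups, it weakens the directing power of this oxygen in steps 2 and 4.

**Step 2**
Reactants: 2 (2,6-dimethoxyphenoxy)tri(propan-2-yl)silane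
Product: 3 (3-bromo-2,6-dimethoxyphenoxy)tri(propan-2-yl)silane
Conditions: NBS (1.0 equiv), MeCN, 0 °C → rt, dark
Reagents that add atoms: N-bromosuccinimide, O=C1CCC(=O)N1Br
Why: Electrophilic aromatic bromination; C3 is ortho to one methoxy group and para to the other, whereas C4 is meta to both and para only to the weakly donating silyloxy group, as in the 4-bromination of 1,2,3-trialkoxybenzenes, and one equivalent limits dibromination.

**Step 3**
Reactants: 3 (3-bromo-2,6-dimethoxyphenoxy)tri(propan-2-yl)silane + 4 3-bromooxetane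
Product: 5 [2,6-dimethoxy-3-(oxetan-3-yl)phenoxy]tri(propan-2-yl)silane
Conditions: NiI2 (10 mol %), 4,4′-di-tert-butyl-2,2′-bipyridine (10 mol %), NaI (25 mol %), pyridine (10 mol %), Zn dust (2 equiv), DMA, 60 °C
Reagents that add atoms: none
Why: Nickel-catalysed reductive cross-electrophile coupling of an aryl bromide with a secondary alkyl bromide (zinc as terminal reductant); the oxetan-3-yl radical is captured by arylnickel(II) and C(sp2)–C(sp3) reductive elimination follows, with the silyl and methyl ethers inert.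

**Step 4**
Reactants: 5 [2,6-dimethoxy-3-(oxetan-3-yl)phenoxy]tri(propan-2-yl)silane
Product: 6 [3-bromo-2,6-dimethoxy-5-(oxetan-3-yl)phenoxy]tri(propan-2-yl)silane
Conditions: NBS (1.0 equiv), MeCN, 0 °C, dark
Reagents that add atoms: N-bromosuccinimide, O=C1CCC(=O)N1Br
Why: Second electrophilic bromination; C5 is the remaining position ortho/para to the two methoxy groups while C4 is meta to both and flanked by the oxetanyl group, and NBS in MeCN in the dark is a neutral ionic bromine source that should spare the oxetane and its benzylic C–H.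

**Step 5**
Reactants: 6 [3-bromo-2,6-dimethoxy-5-(oxetan-3-yl)phenoxy]tri(propan-2-yl)silane + 7 prenylboronic acid pinacol ester
Product: 8 [2,6-dimethoxy-3-(2-methylbut-3-en-2-yl)-5-(oxetan-3-yl)phenoxy]tri(propan-2-yl)silane
Conditions: 7 (1.5 equiv), Pd(OAc)2 (2 mol %), dialkylbiarylphosphine selected for γ-selectivity (4 mol %), aq. K3PO4, MeCN, 70 °C
Reagents that add atoms: none
Why: Ligand-controlled γ-selective Suzuki–Miyaura coupling of a 3,3-disubstituted allylboronate; SE2′ transmetalation places palladium on the tertiary carbon and reductive elimination ahead of σ–π–σ isomerisation forms the aryl–C(CH3)2 bond of the 1,1-dimethylallyl group, while oxetane and TIPS ether tolerate aqueous phosphate.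

**Step 6**
Reactants: 8 [2,6-dimethoxy-3-(2-methylbut-3-en-2-yl)-5-(oxetan-3-yl)phenoxy]tri(propan-2-yl)silane
Product: 10 (2S)-3-bromo-2-(Ar*)propan-1-ol, via TMS ether 9 (not isolated)
Conditions: chiral arylpyrrolidine-derived squaramide hydrogen-bond-donor catalyst (5 mol %), TMSBr (1.3 equiv), t-BuOMe, –78 °C; then 10 % aq. citric acid, 0 °C
Reagents that add atoms: bromotrimethylsilane, C[Si](C)(C)Br
Why: Catalytic enantioselective desymmetrisation of a 3-substituted oxetane with TMSBr; the chiral hydrogen-bond donor binds the bromide of the silyloxetanium ion pair and delivers it by SN2 to one of the two enantiotopic CH2 groups, which sets the only stereocentre (the later C3) as S, and aqueous work-up cleaves the TMS ether.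

**Step 7**
Reactants: 10 (2S)-3-bromo-2-(Ar*)propan-1-ol
Product: 11 (S)-bromide TBS ether
Conditions: TBSCl, imidazole, CH2Cl2, 0 °C → rt
Reagents that add atoms: tert-butylchlorodimethylsilane, CC(C)(C)[Si](C)(C)Cl
Why: Standard silylation of a primary alcohol; the TBS ether masks the hydroxyl during organolithium formation and is lost in the acid of step 8, and the stereocentre is not involved.

**Step 8**
Reactants: 11 (S)-bromide TBS ether + 12 4,4-dimethoxycyclohexa-2,5-dien-1-one
Product: 18 TIPS-protected (3S)-isoflavan-7-ol, via alkyllithium 13 (not isolated), via lithium quinol-ketal alkoxide 14 (not isolated), via silylated p-quinol 15 (not isolated), via p-quinol diol 16 (not isolated), via oxa-Michael adduct 17 (not isolated)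
Conditions: t-BuLi (2.0 equiv), Et2O–pentane, –78 °C; 12 in THF, –78 °C; then 2 M aq. HCl, THF, –78 → 45 °C
Reagents that add atoms: water, O
Why: Proposed new method: bromine–lithium exchange gives the primary alkyllithium 13, which adds 1,2 to the only carbonyl of 12 (hard organolithiums attack quinone monoketals at C=O at –78 °C) and forms C4–C4a; aqueous acid then hydrolyses the ketal and the TBS ether to p-quinol 16, whose primary hydroxyl adds to the neighbouring β-carbon of the cross-conjugated dienone (6-exo-trig oxa-Michael, forming O1–C8a and closing the pyran ring), and the tertiary, doubly allylic C4a–OH of the dienol form of 17 ionises to an arenium ion that loses the C8a proton, so ring A aromatises with its hydroxyl at C7. The closest known reactions are the 1,2-addition of organolithiums to quinone monoketals to make p-quinols, the acid-catalysed intramolecular oxa-Michael desymmetrisation of 4-substituted cyclohexadienones, and the conjugate addition–dehydration of p-quinols to meta-functionalised phenols; their telescoping into a two-bond chroman annulation is the untested part. No lasting stereocentre is created: C3 comes from 11 and lies two bonds from every reacting centre, and the C4a/C8a centres of 17 are erased on aromatisation, so attack at either diastereotopic β-carbon of the symmetric dienone leads to the same product. Regiochemistry is fixed by the three-atom tether, which can reach only C8a (or its mirror-related C5) and never C8/C6, so the ring-A hydroxyl must end up para to C4a and meta to O1. Chemoselectivity rests on the chain oxygen being a better internal nucleophile for the dienone than the hindered C6′ of ring B, on the aryl TIPS ether and the monosubstituted alkene tolerating dilute HCl at 45 °C, and on aromatisation pulling the reversible oxa-Michael step forward.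

**Step 9**
Reactants: 18 TIPS-protected (3S)-isoflavan-7-ol
Product: 19 (3S)-3-[3-hydroxy-2,4-dimethoxy-5-(2-methylbut-3-en-2-yl)phenyl]-3,4-dihydro-2H-chromen-7-ol
Conditions: TBAF (1.1 equiv), THF, 0 °C; then aq. NH4Cl
Reagents that add atoms: none
Why: Fluoride cleavage of an aryl silyl ether driven by Si–F bond formation; the conditions are non-acidic, so the alkene, the ethers and C3 should be unaffected.

**Compound list**

1 | 2,6-dimethoxyphenol | COc1cccc(OC)c1O | starting material
2 | (2,6-dimethoxyphenoxy)tri(propan-2-yl)silane | COc1cccc(OC)c1O[Si](C(C)C)(C(C)C)C(C)C | intermediate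
3 | (3-bromo-2,6-dimethoxyphenoxy)tri(propan-2-yl)silane | COc1ccc(Br)c(OC)c1O[Si](C(C)C)(C(C)C)C(C)C | intermediate
4 | 3-bromooxetane | BrC1COC1 | starting material
5 | [2,6-dimethoxy-3-(oxetan-3-yl)phenoxy]tri(propan-2-yl)silane | COc1ccc(C2COC2)c(OC)c1O[Si](C(C)C)(C(C)C)C(C)C | intermediate
6 | [3-bromo-2,6-dimethoxy-5-(oxetan-3-yl)phenoxy]tri(propan-2-yl)silane | COc1c(Br)cc(C2COC2)c(OC)c1O[Si](C(C)C)(C(C)C)C(C)C | intermediate
7 | 4,4,5,5-tetramethyl-2-(3-methylbut-2-en-1-yl)-1,3,2-dioxaborolane (prenylboronic acid pinacol ester) | CC(C)=CCB1OC(C)(C)C(C)(C)O1 | starting material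
8 | [2,6-dimethoxy-3-(2-methylbut-3-en-2-yl)-5-(oxetan-3-yl)phenoxy]tri(propan-2-yl)silane | C=CC(C)(C)c1cc(C2COC2)c(OC)c(O[Si](C(C)C)(C(C)C)C(C)C)c1OC | intermediate
9 | [(2S)-3-bromo-2-(Ar*)propoxy]trimethylsilane | C=CC(C)(C)c1cc([C@H](CBr)CO[Si](C)(C)C)c(OC)c(O[Si](C(C)C)(C(C)C)C(C)C)c1OC | intermediate (not isolated)
10 | (2S)-3-bromo-2-(Ar*)propan-1-ol | C=CC(C)(C)c1cc([C@H](CBr)CO)c(OC)c(O[Si](C(C)C)(C(C)C)C(C)C)c1OC | intermediate
11 | [(2S)-3-bromo-2-(Ar*)propoxy](tert-butyl)dimethylsilane | C=CC(C)(C)c1cc([C@H](CBr)CO[Si](C)(C)C(C)(C)C)c(OC)c(O[Si](C(C)C)(C(C)C)C(C)C)c1OC | intermediate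
12 | 4,4-dimethoxycyclohexa-2,5-dien-1-one (p-benzoquinone mono-dimethyl ketal) | COC1(OC)C=CC(=O)C=C1 | starting material
13 | {(2S)-2-(Ar*)-3-[(tert-butyldimethylsilyl)oxy]propyl}lithium | C=CC(C)(C)c1cc([C@H](C[Li])CO[Si](C)(C)C(C)(C)C)c(OC)c(O[Si](C(C)C)(C(C)C)C(C)C)c1OC | intermediate (not isolated)
14 | lithium 1-{(2S)-2-(Ar*)-3-[(tert-butyldimethylsilyl)oxy]propyl}-4,4-dimethoxycyclohexa-2,5-dien-1-olate | C=CC(C)(C)c1cc([C@H](CC2(O[Li])C=CC(OC)(OC)C=C2)CO[Si](C)(C)C(C)(C)C)c(OC)c(O[Si](C(C)C)(C(C)C)C(C)C)c1OC | intermediate (not isolated)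
15 | 4-{(2S)-2-(Ar*)-3-[(tert-butyldimethylsilyl)oxy]propyl}-4-hydroxycyclohexa-2,5-dien-1-one | C=CC(C)(C)c1cc([C@H](CC2(O)C=CC(=O)C=C2)CO[Si](C)(C)C(C)(C)C)c(OC)c(O[Si](C(C)C)(C(C)C)C(C)C)c1OC | intermediate (not isolated)
16 | 4-hydroxy-4-[(2S)-3-hydroxy-2-(Ar*)propyl]cyclohexa-2,5-dien-1-one | C=CC(C)(C)c1cc([C@H](CC2(O)C=CC(=O)C=C2)CO)c(OC)c(O[Si](C(C)C)(C(C)C)C(C)C)c1OC | intermediate (not isolated)
17 | (3S)-3-(Ar*)-4a-hydroxy-2,3,4,4a,8,8a-hexahydro-7H-chromen-7-one (cis-fused; both C4a/C8a diastereomers, which converge) | C=CC(C)(C)c1cc([C@H]2COC3CC(=O)C=CC3(O)C2)c(OC)c(O[Si](C(C)C)(C(C)C)C(C)C)c1OC | intermediate (not isolated)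
18 | (3S)-3-(Ar*)-3,4-dihydro-2H-chromen-7-ol | C=CC(C)(C)c1cc([C@H]2COc3cc(O)ccc3C2)c(OC)c(O[Si](C(C)C)(C(C)C)C(C)C)c1OC | intermediate
19 | (3S)-3-[3-hydroxy-2,4-dimethoxy-5-(2-methylbut-3-en-2-yl)phenyl]-3,4-dihydro-2H-chromen-7-ol | C=CC(C)(C)c1cc([C@H]2COc3cc(O)ccc3C2)c(OC)c(O)c1OC | target

**Totals**

Total step count: 9. Longest linear sequence: 9 steps (1 → 19); compounds 4, 7 and 12 are purchased.

**Steps most likely to fail**

Step 8 (proposed new method). The bromine–lithium exchange on a primary bromide may be accompanied by Wurtz-type coupling or O→C silyl migration. The hydroxy enone may also stall before dehydrative aromatisation, or the dienone may be captured by C6′ of ring B instead of the chain oxygen. The fallback uses known chemistry, sets out from 11 and returns at 19. Zinc insertion (Zn dust, LiCl, THF, 45 °C) should give the alkylzinc bromide F1. Negishi coupling (PdCl2(dppf), THF, 50 °C) with (4-bromo-3-chlorophenoxy)tri(propan-2-yl)silane F2, prepared from commercial 4-bromo-3-chlorophenol with TIPSCl and imidazole, should take place at the C–Br bond and give the chloroarene F3. PPTS in MeOH should remove only the primary TBS ether to give the alcohol F4. Intramolecular palladium-catalysed C–O coupling (Pd(OAc)2, a bulky di-tert-butyl(biaryl)phosphine, Cs2CO3, toluene, 80 °C) should close the pyran ring to the bis-silyl ether F5. TBAF then removes both TIPS groups and gives 19.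

Step 6. Enantiofacial discrimination may be insufficient for an aryl group with an ortho substituent, and the 2-methoxy oxygen may open the activated oxetane itself (neighbouring-group participation with loss of the methyl group). The fallback sets out from 8 and returns at 10. Acid-catalysed hydrolysis of the oxetane (dilute H2SO4, dioxane–water, 40 °C) should give the prochiral diol F6. Lipase-catalysed desymmetrising acetylation (vinyl acetate, Pseudomonas cepacia or porcine pancreatic lipase, chosen by screening for the arm it acylates) should give the (R)-monoacetate F7. Appel bromination of the free arm (CBr4, PPh3, CH2Cl2, 0 °C) should give the (S)-bromo acetate F8. Acidic methanolysis (catalytic HCl in MeOH, rt) removes the acetate and gives 10.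

Step 5. γ-Selectivity may be lost through σ–π–σ isomerisation to the linear prenyl arene, and reductive elimination may be slow where a quaternary carbon has to form next to an ortho-methoxy group. The fallback sets out from 6 and returns at 8. Palladium-catalysed α-arylation of 2-methylpropanal (Pd(OAc)2, rac-BINAP, Cs2CO3, dioxane, 80 °C) should give the α-aryl aldehyde F9, which cannot enolise. Wittig methylenation (Ph3PCH3Br, KOt-Bu, THF, 0 °C → rt) then gives 8.

**Further compounds**

F1 | step 8 | bromo{(2S)-2-(Ar*)-3-[(tert-butyldimethylsilyl)oxy]propyl}zinc | C=CC(C)(C)c1cc([C@H](C[Zn]Br)CO[Si](C)(C)C(C)(C)C)c(OC)c(O[Si](C(C)C)(C(C)C)C(C)C)c1OC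
F2 | step 8 | (4-bromo-3-chlorophenoxy)tri(propan-2-yl)silane | CC(C)[Si](Oc1ccc(Br)c(Cl)c1)(C(C)C)C(C)C
F3 | step 8 | tert-butyl{[(2S)-3-(2-chloro-4-{[tri(propan-2-yl)silyl]oxy}phenyl)-2-(Ar*)propyl]oxy}dimethylsilane | C=CC(C)(C)c1cc([C@H](Cc2ccc(O[Si](C(C)C)(C(C)C)C(C)C)cc2Cl)CO[Si](C)(C)C(C)(C)C)c(OC)c(O[Si](C(C)C)(C(C)C)C(C)C)c1OC
F4 | step 8 | (2S)-3-(2-chloro-4-{[tri(propan-2-yl)silyl]oxy}phenyl)-2-(Ar*)propan-1-ol | C=CC(C)(C)c1cc([C@H](Cc2ccc(O[Si](C(C)C)(C(C)C)C(C)C)cc2Cl)CO)c(OC)c(O[Si](C(C)C)(C(C)C)C(C)C)c1OC
F5 | step 8 | {[(3S)-3-(Ar*)-3,4-dihydro-2H-chromen-7-yl]oxy}tri(propan-2-yl)silane | C=CC(C)(C)c1cc([C@H]2COc3cc(O[Si](C(C)C)(C(C)C)C(C)C)ccc3C2)c(OC)c(O[Si](C(C)C)(C(C)C)C(C)C)c1OC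
F6 | step 6 | 2-(Ar*)propane-1,3-diol | C=CC(C)(C)c1cc(C(CO)CO)c(OC)c(O[Si](C(C)C)(C(C)C)C(C)C)c1OC
F7 | step 6 | (2R)-3-hydroxy-2-(Ar*)propyl acetate | C=CC(C)(C)c1cc([C@H](CO)COC(C)=O)c(OC)c(O[Si](C(C)C)(C(C)C)C(C)C)c1OC
F8 | step 6 | (2S)-3-bromo-2-(Ar*)propyl acetate | C=CC(C)(C)c1cc([C@H](CBr)COC(C)=O)c(OC)c(O[Si](C(C)C)(C(C)C)C(C)C)c1OC
F9 | step 5 | 2-[2,4-dimethoxy-5-(oxetan-3-yl)-3-{[tri(propan-2-yl)silyl]oxy}phenyl]-2-methylpropanal | O=CC(C)(C)c1cc(C2COC2)c(OC)c(O[Si](C(C)C)(C(C)C)C(C)C)c1OC
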